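Locants follow the target throughout: ring A is C1–C6; C12 is the CH2O carbon on C1; C7 is the cage CH2 between C6 and C8; C8, C9 and C10 are the cyclopropane carbons (C8 on C7, C9 on C1, C10 carrying the methyl group); C11 is the oxygenated cage carbon between C6 and C10. "Upper face" of ring A means the face that carries C12.

## The problem

The target is a nortricyclene (cyclopropane C8–C9–C10, apex C6, bridges C1, C7 and C11) fused across C1–C6 to cyclohexane ring A. C1, C6 and C5 are three contiguous fully substituted carbons, and C10 is a fourth quaternary centre inside the cage. Of the eight stereocentres, C8, C9 and C10 follow from the cage once C1 and C6 are fixed, and C6 can be set from C1 by a ring closure that can reach only one face. C11, whose oxygen points to the C7 side, has to be set in the step that creates it, because a later reduction of a C11 ketone has no reliable bias toward that epimer. The cis C3/C4 oxygens sit on the upper face of ring A, which already carries C12 and an axial C5 methyl group, so the C3 acetate is axial and any reagent that simply takes the open face gives the wrong diastereomer. The three acetates exclude late strong base or hydride, the cyclopropane dislikes strong acid and hard electrophiles, and the free C4 hydroxyl beside the C3 acetate excludes a blanket acetylation at the end. The feature that opens the route is that C11 bears oxygen and C6 is β to the C4 oxygen through C5: as an aldehyde carbon and an enone β-carbon both are electrophiles, so their union is a reductive coupling, and it leaves an enolate on C5 for the second methyl group. The C9–C10 bond spans two carbons that face each other across a bicyclo[2.2.1]heptane, which invites a carbene insertion into the endo C10–H bond.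

## Retrosynthesis

**C3–O and C4–O.** Target 26 is taken back to the ring A alkene 23 (C3=C4) by a Woodward cis-hydroxylation. Osmylation would come from the open lower face, and α-oxygenation of a C4 ketone would place the C3 oxygen equatorial, trans to C12. The Woodward sequence attacks the open face with the electrophile and then inverts twice, so both oxygens end on the hindered face. Hydrolysis of its acetoxonium ion leaves the ester on the axial oxygen (C3) and the equatorial C4 hydroxyl free, which is the target's pattern without any selective acylation. Alkene 23 has no ring A stereocentre and no free hydroxyl. The forward step needs the iodonium ion on the lower face, acetate attack at C3 and not at neopentyl C4, and an untouched cyclopropane.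

**Ester and ether C–O bonds.** Diacetate 23 comes from diol 22, and 22 from bis(benzyl ether) 21. The acetates are put on only after the last strongly basic step. Dissolving-metal cleavage is chosen for the benzyl groups because hydrogenolysis would saturate C3=C4.

**C9–C10 and the C3=C4 double bond.** Both are traced to carbenes generated from bis(tosylhydrazone) 19 of diketone 18. The C9 carbene has no hydrogen that can shift (C1 is quaternary, C8 a bridgehead) and faces the endo C10–H bond. The C4 carbene has only the C3 hydrogens to shift. Closing the cyclopropane by 1,3-elimination instead would need a C11 ketone, whose reduction favours the wrong C11 epimer, and a separate olefination of C4 would add three steps. The cage is simplified to a norbornanone and ring A to a cyclohexanone. The forward step requires C10–H endo (methyl exo) and a masked C11 oxygen, hence benzyl ether 18 from alcohol 17.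

**C6–C11 and C5–CH3 (key step).** Tricycle 17 is cut to aldehyde-enone 15. Aldol or Michael polarity cannot join two acceptor carbons. An acyl anion addition would give a C11 ketone and postpone C11 to an unfavourable reduction. A tin hydride radical closure would leave no enolate for the methyl group. A reductive ketyl–enone cyclisation with divalent samarium forms the bond, sets C11 and C6 and delivers the C5 enolate in one operation. The precursor 15 is bicyclic with three stereocentres instead of five and with one quaternary carbon instead of three. The forward step needs the C8 arm trans to C12, because in the target C11 and C12 are trans across C1–C6, and it needs C10 configured so that its methyl group ends exo.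

**C8–C10.** Aldehyde 15 comes from alkene 14 by ozonolysis, and 14 from ketone 10 and (Z)-but-2-en-1-ol 11 by a ketal Claisen rearrangement. Acid-mediated enol ether formation is regiodefined (C9 can enolise only toward C8) and avoids base, which would deprotonate the enone at C7 or C3. A direct crotylation would give the linear isomer, and a nitroalkene Michael addition offers no control at C10. The chair transition state on the face opposite C12 gives the arm trans to C12. The Z-alkene is required: the E-isomer through the same chair gives the C10 epimer, whose methyl group would end endo and block the later insertion.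

**C12.** Benzyl ether 10 is derived from alcohol 9, and 9 from the angular allyl compound 6 through propenyl isomer 7 by loss of two carbons. A 2-(alkoxymethyl)-1,3-dione is not a practical annulation partner, whereas the angular allyl group is a standard handle.

**Ring A.** Enedione 6 is opened at C5=C6 (aldol condensation) and C1–C2 (Michael addition) to triketone 5, made from 2-allyl dione 3 and ethyl vinyl ketone 4. Dione 3 comes from cyclopentane-1,3-dione 1 and allyl bromide 2. The amino acid-catalysed aldol step supplies the absolute configuration at C1, from which all other centres are derived.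

## Roads not taken

**Alternative 1:** The cut is C6–C11 and C1–C9 together.
- Forward step: dehydrochlorination of dienoyl chloride A1 gives vinylketene A2, which adds across the C1=C6 alkene of ring A to give bicyclo[3.1.1]heptenone A3; a 1,2-acyl shift then moves C11 from C9 to C10 and closes the cyclopropane.
- Merits: both ring-fusion quaternary carbons form in one step, the complete cage is reached two operations after A1, and the ring A diol is in place as an acetonide before any cyclopropane exists.
- Weak points: both alkene carbons are fully substituted, so nothing biases the bridged over the fused mode of (2+2) addition. The facial sense depends on an acetonide two atoms away. A2 can dimerise or electrocyclise. The cage arrives with a C11 ketone, whose easiest reduction (hydride from the C7 side) puts the hydroxyl toward ring A, the wrong epimer. The hindered-face diol problem is moved earlier but not removed.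
- Comparison: in cage-building step count this road is shorter than the chosen one, which needs steps 7–12. The chosen plan sets against that a ring closure of an established type, C11 fixed during C–C bond formation in 17, and absolute configuration from a cheap amino acid.

**Alternative 2:** The cut is C3–C4, made last.
- Forward step: an N-heterocyclic carbene turns the C3 aldehyde of cage dialdehyde A4 into an acyl anion equivalent that adds to the neopentyl C4 aldehyde and gives ring A hydroxy ketone A5.
- Merits: C4 is set under catalyst control, the two ring A oxygens emerge chemically distinct, no electrophile comes near the cyclopropane, and the C11 and C12 acetates are already present.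
- Weak points: the cut leaves the real difficulty, a cage with three contiguous quaternary carbons bearing two aldehyde arms, entirely inside A4. Aldehyde–aldehyde benzoin closure is reversible, the enolisable C3 aldehyde can undergo aldol reaction, and the α-ketol can isomerise. A5 still needs reduction at C3 to the axial alcohol and then acetylation of that hindered hydroxyl beside a free C4 hydroxyl.
- Comparison: for differentiating C3 from C4 by oxidation level this road is as good as or better than the chosen endgame. The chosen plan offers ring A at no cost from the annulation, a key step that builds the quaternary centres, and a last step whose intrinsic regiochemistry already gives the axial ester.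

**Alternative 3:** The cut is C1–C9, C8–C10 and C6–C7 in one step.
- Forward step: Lewis acid activation of dienone A6, conrotatory closure to C1–C9, and capture of the oxyallyl cation by phenyl vinyl sulfide A7 give bicyclo[2.2.1]heptan-7-one A8.
- Merits: the highest bond economy of all four plans (three C–C bonds, two rings and the quaternary carbons C1, C6 and C10 from two fragments).
- Weak points: closure onto a fully substituted C1 next to C6 is slow. The sense of conrotation is steered only by the distant ring A carbonate. The orientation and face of the sulfide capture are two further selectivities in the same step. Afterwards the C8–C9 cyclopropane bond, desulfurisation and a stereoselective reduction of the bridging C11 ketone all remain.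
- Comparison: this road clearly beats the chosen plan in bonds formed per step. The chosen plan is longer, but each stereocentre has a single identified control element and each ring closure a close analogy.

Key step: step 9

Remark: (Z)-but-2-en-1-ol 11 is taken as a purchasable reagent, and hydroxy diketone 17 is treated as the open form, since hemiketal closure onto C4 would create a fully substituted carbon beside the gem-dimethyl carbon and would reopen under the benzylation conditions.

## Route

Step 1
Reactants: 1 cyclopentane-1,3-dione; 2 allyl bromide
Product: 3 2-allylcyclopentane-1,3-dione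
Conditions: NaOH (1 equiv), H2O, rt → 50 °C
Reagents that add atoms: none
Why: C-allylation of the 1,3-dione anion in water, where hydrogen bonding to the enolate oxygens favours attack through carbon; no stereocentre is formed.

Step 2
Reactants: 3 2-allylcyclopentane-1,3-dione; 4 ethyl vinyl ketone
Product: 5 2-allyl-2-(3-oxopentyl)cyclopentane-1,3-dione
Conditions: Et3N (cat.), EtOAc, rt → 50 °C
Reagents that add atoms: none
Why: Michael addition of the acidic 2-substituted dione to the enone forms the C1–C2 bond; the triketone is achiral because the two ring carbonyls are enantiotopic.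

Step 3
Reactants: 5 2-allyl-2-(3-oxopentyl)cyclopentane-1,3-dione
Product: 6 (7aR)-7a-allyl-4-methyl-2,3,7,7a-tetrahydro-1H-indene-1,5(6H)-dione
Conditions: L-phenylalanine (1 equiv), (+)-camphor-10-sulfonic acid (0.5 equiv), DMF, 30 → 70 °C
Reagents that add atoms: none
Why: Amino acid-catalysed enamine aldol condensation (Hajos–Parrish reaction): the side-chain enamine attacks one of the two enantiotopic ring carbonyls in a carboxylic acid-directed transition state and the ketol dehydrates to the C5=C6 enone. The L-amino acid sets C1 in the spatial sense of the (S)-methyl series, which is the sense the target needs.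

Step 4
Reactants: 6 (7aR)-7a-allyl-4-methyl-2,3,7,7a-tetrahydro-1H-indene-1,5(6H)-dione
Product: 7 (7aR)-4-methyl-7a-[(E)-prop-1-enyl]-2,3,7,7a-tetrahydro-1H-indene-1,5(6H)-dione
Conditions: PdCl2(MeCN)2 (5 mol %), toluene, 80 °C
Reagents that add atoms: none
Why: Metal-catalysed alkene isomerisation moves the terminal double bond one position into the more stable internal place (mainly E; a minor Z isomer converges in step 5); C1 is not touched.

Step 5
Reactants: 7 (7aR)-4-methyl-7a-[(E)-prop-1-enyl]-2,3,7,7a-tetrahydro-1H-indene-1,5(6H)-dione
Product: 9 (7aS)-7a-(hydroxymethyl)-4-methyl-2,3,7,7a-tetrahydro-1H-indene-1,5(6H)-dione, via angular C12 aldehyde 8 (not isolated)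
Conditions: O3, CH2Cl2, −78 °C; Me2S, −78 °C → rt; then LiAlH(OtBu)3 (1.1 equiv), THF, −78 °C, cold AcOH quench
Reagents that add atoms: ozone, [O-][O+]=O
Why: Ozonolysis cleaves the electron-rich propenyl group much faster than the electron-poor tetrasubstituted enone. The bulky alkoxyaluminium hydride then reduces the aldehyde at −78 °C while the neopentyl C9 ketone and the enone remain, and the cold acidic quench avoids retro-aldol loss of formaldehyde.

Step 6
Reactants: 9 (7aS)-7a-(hydroxymethyl)-4-methyl-2,3,7,7a-tetrahydro-1H-indene-1,5(6H)-dione
Product: 10 (7aS)-7a-[(benzyloxy)methyl]-4-methyl-2,3,7,7a-tetrahydro-1H-indene-1,5(6H)-dione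
Conditions: BnOC(=NH)CCl3 (1.5 equiv), TfOH (5 mol %), CH2Cl2/cyclohexane, 0 °C → rt
Reagents that add atoms: benzyl 2,2,2-trichloroacetimidate, ClC(Cl)(Cl)C(=N)OCc1ccccc1
Why: Acid-catalysed benzyl transfer from the trichloroacetimidate forms the ether without an alkoxide, so the β-hydroxy ketone cannot undergo retro-aldol cleavage.

Step 7
Reactants: 10 (7aS)-7a-[(benzyloxy)methyl]-4-methyl-2,3,7,7a-tetrahydro-1H-indene-1,5(6H)-dione; 11 (Z)-but-2-en-1-ol
Product: 14 enedione with a but-3-en-2-yl arm on C8 trans to C12 (C10 methyl), via C9 dimethyl ketal 12 (not isolated), via crotyl enol ether 13 (not isolated)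
Conditions: HC(OMe)3, MeOH, PPTS (cat.), rt; evaporate; then 11 (5 equiv), EtCO2H (cat.), xylene, 140 °C, MeOH distilled off
Reagents that add atoms: none
Why: Ketal Claisen rearrangement: the saturated C9 carbonyl ketalises before the conjugated one, and alcohol exchange with loss of methanol can give an enol ether only toward C8 because C1 is quaternary. The [3,3] shift through a chair on the ring face opposite C12 places the arm trans to C12. The Z-alkene places the C10 methyl group so that, after the cage closes, it is exo and C10–H is endo.

Step 8
Reactants: 14 enedione with a but-3-en-2-yl arm on C8 trans to C12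
Product: 15 (2R)-2-[(2S,7aS)-7a-[(benzyloxy)methyl]-4-methyl-1,5-dioxo-2,3,5,6,7,7a-hexahydro-1H-inden-2-yl]propanal
Conditions: O3, CH2Cl2, −78 °C; PPh3, −78 °C → rt; used without chromatography
Reagents that add atoms: ozone, [O-][O+]=O
Why: Ozonolysis of the monosubstituted vinyl group is much faster than attack on the tetrasubstituted enone or the benzyl ether. The neutral phosphine work-up and direct use protect the epimerisable C10 and C8 centres.

Step 9
Reactants: 15 (2R)-2-[(2S,7aS)-7a-[(benzyloxy)methyl]-4-methyl-1,5-dioxo-2,3,5,6,7,7a-hexahydro-1H-inden-2-yl]propanal
Product: 17 tricyclic hydroxy diketone (C11 exo carbinol; C4 and C9 ketones; C5 gem-dimethyl), via samarium enolate 16 (not isolated)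
Conditions: SmI2 (2.3 equiv), HMPA (10 equiv), THF, −78 °C; then MeI (10 equiv), −78 °C → rt
Reagents that add atoms: iodomethane, CI
Why: Electron transfer from divalent samarium to the aldehyde gives a C11 ketyl that adds to the enone β-carbon C6, and a second electron turns the C5 radical into the trivalent samarium enolate 16, which iodomethane C-methylates to complete the gem-dimethyl group. The closest known reaction type is the SmI2/HMPA aldehyde–enone ketyl–olefin cyclisation with alkyl halide trapping of the samarium enolate. The ring closed is the cyclopentane C6–C7–C8–C10–C11, the second two-carbon bridge of the bicyclo[2.2.1]heptane, by a 5-exo-trig closure. C6 is controlled by the tether, which hangs from C8 on the face opposite C12 and can reach C6 only there, so C11 ends trans and C7 cis to C12. C11 is controlled by sterics: the oxygen with its HMPA-solvated samarium takes the outer position beside C7, because the inner one lies under C1 and the C2 methylene, and HMPA also suppresses a chelate to the C9 carbonyl that would pull the oxygen inward. C8 and C10 are carried through unchanged, so the methyl group ends exo and C10–H endo. The step needs reduction of the aldehyde before the hindered, unconjugated C9 ketone, which low temperature and near-stoichiometric reductant should secure, and C- rather than O-methylation, which the soft electrophile favours.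

Step 10
Reactants: 17 tricyclic hydroxy diketone
Product: 18 C11 benzyl ether of 17
Conditions: 2-benzyloxy-1-methylpyridinium triflate (2 equiv), MgO, PhCF3, 85 °C
Reagents that add atoms: 2-benzyloxy-1-methylpyridinium trifluoromethanesulfonate, C[n+]1ccccc1OCc1ccccc1.[O-]S(=O)(=O)C(F)(F)F
Why: Neutral thermal benzyl transfer etherifies the hindered secondary alcohol without enolising the C4 ketone. The ether keeps the C11 oxygen from intercepting the C4 carbene or protonating the diazo intermediates in step 12.

Step 11
Reactants: 18 C11 benzyl ether of 17
Product: 19 C4,C9-bis(tosylhydrazone) of 18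
Conditions: TsNHNH2 (3 equiv), EtOH, HCl (cat.), 80 °C
Reagents that add atoms: 4-methylbenzenesulfonohydrazide, Cc1ccc(cc1)S(=O)(=O)NN
Why: Acid-catalysed condensation converts both ketones, each flanked by one quaternary carbon, into tosylhydrazones; no stereocentre changes.

Step 12
Reactants: 19 C4,C9-bis(tosylhydrazone) of 18
Product: 21 nortricyclene with ring A C3=C4 alkene and benzyl ethers on C11 and C12, via bis(diazo) compound 20 (not isolated)
Conditions: NaH (2.4 equiv), diglyme, rt → 150 °C
Reagents that add atoms: none
Why: Twofold aprotic Bamford–Stevens reaction: the sodium salts lose sulfinate and then nitrogen to give two carbenes. The C9 carbene has no hydrogen that can shift and inserts into the facing endo C10–H bond with retention, closing the cyclopropane and fixing C9 and C10. The C4 carbene undergoes a 1,2-hydrogen shift from C3, the only neighbour that carries hydrogen, to give the C3=C4 alkene.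

Step 13
Reactants: 21 nortricyclene with ring A C3=C4 alkene and benzyl ethers on C11 and C12
Product: 22 C11,C12-diol
Conditions: Li, NH3(l), THF, −78 °C; NH4Cl
Reagents that add atoms: none
Why: Dissolving-metal (Birch-type) cleavage removes both benzyl ethers, while the isolated alkene and the unconjugated cyclopropane are not reduced.

Step 14
Reactants: 22 C11,C12-diol
Product: 23 C11,C12-diacetate
Conditions: Ac2O, Et3N, DMAP (cat.), CH2Cl2, rt
Reagents that add atoms: acetic anhydride, CC(=O)OC(C)=O
Why: DMAP-catalysed acylation esterifies the primary and the hindered secondary hydroxyl; both are wanted as acetates, so no selectivity is needed.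

Step 15
Reactants: 23 C11,C12-diacetate
Product: 26 target CNP0197219.1, via trans iodo acetate 24 (not isolated), via acetoxonium ion 25 (not isolated)
Conditions: I2 (1.1 equiv), AgOAc (2.2 equiv), AcOH, rt, dark; then H2O (1.5 equiv), 90 °C
Reagents that add atoms: silver acetate, CC(=O)[O-].[Ag+]; water, O
Why: Woodward cis-hydroxylation: the iodonium ion forms on the more open lower face and acetate opens it trans-diaxially at C3 from the upper face (Fürst–Plattner rule; C4 is neopentyl). Silver-assisted displacement of the C4 iodide by the ester carbonyl then gives the cis-fused acetoxonium ion on the upper face. Its hydrolysis leaves the ester on the axial oxygen, so the C3 acetate and the free equatorial C4 hydroxyl both arise on the C12 face.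

## Compound list

1 | cyclopentane-1,3-dione | O=C1CCC(=O)C1 | starting material
2 | allyl bromide (3-bromoprop-1-ene) | C=CCBr | starting material
3 | 2-allylcyclopentane-1,3-dione | C=CCC1C(=O)CCC1=O | intermediate
4 | ethyl vinyl ketone (pent-1-en-3-one) | CCC(=O)C=C | starting material
5 | 2-allyl-2-(3-oxopentyl)cyclopentane-1,3-dione | C=CCC1(CCC(=O)CC)C(=O)CCC1=O | intermediate
6 | (7aR)-7a-allyl-4-methyl-2,3,7,7a-tetrahydro-1H-indene-1,5(6H)-dione (angular allyl on C1; C9 and C4 ketones; C5=C6) | C=CC[C@]12CCC(=O)C(C)=C1CCC2=O | intermediate
7 | (7aR)-4-methyl-7a-[(E)-prop-1-enyl]-2,3,7,7a-tetrahydro-1H-indene-1,5(6H)-dione | C/C=C/[C@]12CCC(=O)C(C)=C1CCC2=O | intermediate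
8 | (7aS)-4-methyl-1,5-dioxo-1,2,3,5,6,7-hexahydro-7aH-indene-7a-carbaldehyde (C12 aldehyde; not isolated) | O=C[C@]12CCC(=O)C(C)=C1CCC2=O | intermediate
9 | (7aS)-7a-(hydroxymethyl)-4-methyl-2,3,7,7a-tetrahydro-1H-indene-1,5(6H)-dione | OC[C@]12CCC(=O)C(C)=C1CCC2=O | intermediate
10 | (7aS)-7a-[(benzyloxy)methyl]-4-methyl-2,3,7,7a-tetrahydro-1H-indene-1,5(6H)-dione | c1ccccc1COC[C@]12CCC(=O)C(C)=C1CCC2=O | intermediate
11 | (Z)-but-2-en-1-ol | C/C=C\CO | starting material
12 | C9 dimethyl ketal of 10 (not isolated) | c1ccccc1COC[C@]12CCC(=O)C(C)=C1CCC2(OC)OC | intermediate
13 | C9 (Z)-but-2-enyl enol ether of 10, double bond C8=C9 (not isolated) | c1ccccc1COC[C@]12CCC(=O)C(C)=C1CC=C2OC/C=C\C | intermediate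
14 | (2S,7aS)-7a-[(benzyloxy)methyl]-2-[(2S)-but-3-en-2-yl]-4-methyl-2,3,7,7a-tetrahydro-1H-indene-1,5(6H)-dione (arm on C8 trans to C12) | c1ccccc1COC[C@]12CCC(=O)C(C)=C1C[C@@H]([C@@H](C)C=C)C2=O | intermediate
15 | (2R)-2-[(2S,7aS)-7a-[(benzyloxy)methyl]-4-methyl-1,5-dioxo-2,3,5,6,7,7a-hexahydro-1H-inden-2-yl]propanal (key-step precursor; C11 aldehyde) | c1ccccc1COC[C@]12CCC(=O)C(C)=C1C[C@@H]([C@@H](C)C=O)C2=O | intermediate
16 | trivalent samarium C4 enolate and C11 alkoxide of the cyclised tricycle (not isolated) | c1ccccc1COC[C@]12CCC(O[Sm](I)I)=C(C)[C@]13C[C@@H]([C@@H](C)[C@H]3O[Sm](I)I)C2=O | intermediate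
17 | tricyclic hydroxy diketone: ring A cyclohexanone (C4=O, C5 gem-dimethyl) fused at C1–C6 to a bicyclo[2.2.1]heptan-2-one (C9=O; bridgeheads C6 and C8; C7 one-carbon bridge); C12 benzyloxymethyl exo and C2 endo on C1; C10 methyl exo; C11 hydroxyl exo (toward C7) | c1ccccc1COC[C@]12CCC(=O)C(C)(C)[C@]13C[C@@H]([C@@H](C)[C@H]3O)C2=O | intermediate
18 | C11 benzyl ether of 17 | c1ccccc1COC[C@]12CCC(=O)C(C)(C)[C@]13C[C@@H]([C@@H](C)[C@H]3OCc4ccccc4)C2=O | intermediate
19 | C4,C9-bis(4-methylbenzenesulfonylhydrazone) of 18 | c1ccccc1COC[C@]12CCC(=NNS(=O)(=O)c4ccc(C)cc4)C(C)(C)[C@]13C[C@@H]([C@@H](C)[C@H]3OCc5ccccc5)C2=NNS(=O)(=O)c6ccc(C)cc6 | intermediate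
20 | C4,C9-bis(diazo) compound derived from 19 (not isolated) | c1ccccc1COC[C@]12CCC(=[N+]=[N-])C(C)(C)[C@]13C[C@@H]([C@@H](C)[C@H]3OCc4ccccc4)C2=[N+]=[N-] | intermediate
21 | nortricyclene (cyclopropane C8–C9–C10) fused at C1–C6 to cyclohex-3-ene ring A (C3=C4, C5 gem-dimethyl); benzyloxymethyl on C1, benzyloxy on C11 (toward C7), methyl on C10 | c1ccccc1COC[C@]12CC=CC(C)(C)[C@]13C[C@@H]1[C@H]2[C@]1(C)[C@H]3OCc4ccccc4 | intermediate
22 | C11,C12-diol corresponding to 21 | OC[C@]12CC=CC(C)(C)[C@]13C[C@@H]1[C@H]2[C@]1(C)[C@H]3O | intermediate
23 | C11,C12-diacetate of 22 | CC(=O)OC[C@]12CC=CC(C)(C)[C@]13C[C@@H]1[C@H]2[C@]1(C)[C@H]3OC(C)=O | intermediate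
24 | trans-diaxial iodo acetate: C3 acetoxy on the upper face, C4 iodide on the lower face (not isolated) | CC(=O)OC[C@]12C[C@H](OC(C)=O)[C@@H](I)C(C)(C)[C@]13C[C@@H]1[C@H]2[C@]1(C)[C@H]3OC(C)=O | intermediate
25 | cis-fused 2-methyl-1,3-dioxolan-2-ylium ion spanning the C3 and C4 oxygens on the upper face (not isolated) | CC(=O)OC[C@]12C[C@@H]4O[C+](C)O[C@@H]4C(C)(C)[C@]13C[C@@H]1[C@H]2[C@]1(C)[C@H]3OC(C)=O | intermediate
26 | CNP0197219.1: C3, C11 and C12 triacetate with free C4 hydroxyl | CC(=O)OC[C@]12C[C@H](OC(C)=O)[C@H](O)C(C)(C)[C@]13C[C@@H]1[C@H]2[C@]1(C)[C@H]3OC(C)=O | target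

## Step count and least certain steps

Total step count: 15. Longest linear sequence: 15 (fully linear from 1).

**Step 9 (key step).**
- Risk: failure of C-methylation. The trivalent samarium enolate is a weak carbon nucleophile and C5 is shielded by the new quaternary C6, so protonation on work-up or O-methylation may win. A second concern is leakage to the C11 epimer if the ketyl oxygen turns inward. The first adjustment for that is a change of additive only.
- Fallback: from 15 the same reductive cyclisation is run and the enolate is silylated in the flask with Me3SiCl/Et3N to give the C4 trimethylsilyl enol ether C11 trimethylsilyl ether F1. Treatment of F1 with anhydrous benzyltrimethylammonium fluoride and iodomethane in THF releases the regiodefined ammonium enolate, which is methylated at C5. The fluoride work-up also frees the C11 hydroxyl, and the route is rejoined at 17.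

**Step 7.**
- Risk: poor conversion to the enol ether at the neopentyl C9 carbonyl under acid, with competing dienol ether formation at C4 or Z to E scrambling of the allylic alcohol. In addition, erosion of the chair preference is possible, because the pseudo-axial methyl group of the Z-alkene lies under the five-membered ring, and that would leak into the C10 epimer.
- Fallback: from 10, condensation with hydrazine at the saturated carbonyl gives the C9 hydrazone F2. Iodine and tetramethylguanidine convert F2 into the C9 vinyl iodide F3 (Barton vinyl iodide synthesis). CuI-catalysed C–O coupling of F3 with 11 (3,4,7,8-tetramethyl-1,10-phenanthroline, Cs2CO3, toluene, 80 → 120 °C) builds the same enol ether 13 without acid, and it rearranges in the same flask to 14.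

**Step 12.**
- Risk: incomplete or unselective decomposition when two carbenes are generated in one flask. At C4, methyl migration or insertion into a C5 methyl group can compete with the hydrogen shift, and the C11 ether oxygen can be intercepted.
- Fallback: from 18, KN(SiMe3)2 and PhNTf2 give the C4 enol triflate F4, since C9 cannot enolise. Pd(OAc)2/PPh3 with HCO2H/Bu3N reduces F4 to the ring A alkene ketone F5. F5 is condensed with 4-methylbenzenesulfonohydrazide to the C9 mono-tosylhydrazone F6. NaH in diglyme at 150 °C then generates only the C9 carbene and gives 21.

**Step 15.**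
- Risk: diversion of the silver-assisted ionisation at neopentyl C4 into a methyl shift from C5, electrophilic opening of the cyclopropane by the iodine reagent, or slow acetate entry into the crowded upper face at C3.
- Fallback: from 23, dimethyldioxirane gives the lower-face C3,C4-epoxide F7. Acetic acid opens F7 trans-diaxially at C3 to the C3 acetate C4 lower-face alcohol F8, without a cation at C4. Dess–Martin periodinane oxidises F8 to the C3-acetoxy C4 ketone F9. NaBH4/CeCl3 in MeOH at −78 °C delivers hydride to the open lower face of F9 and gives 26.

## Further compounds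

F1 | step 9 | C4 trimethylsilyl enol ether C11 trimethylsilyl ether of the cyclised tricycle | c1ccccc1COC[C@]12CCC(O[Si](C)(C)C)=C(C)[C@]13C[C@@H]([C@@H](C)[C@H]3O[Si](C)(C)C)C2=O
F2 | step 7 | C9 hydrazone of 10 | c1ccccc1COC[C@]12CCC(=O)C(C)=C1CCC2=NN
F3 | step 7 | C9 vinyl iodide of 10 (C8=C9) | c1ccccc1COC[C@]12CCC(=O)C(C)=C1CC=C2I
F4 | step 12 | C4 enol triflate of 18 (C3=C4) | c1ccccc1COC[C@]12CC=C(OS(=O)(=O)C(F)(F)F)C(C)(C)[C@]13C[C@@H]([C@@H](C)[C@H]3OCc4ccccc4)C2=O
F5 | step 12 | ring A C3=C4 alkene with C9 ketone | c1ccccc1COC[C@]12CC=CC(C)(C)[C@]13C[C@@H]([C@@H](C)[C@H]3OCc4ccccc4)C2=O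
F6 | step 12 | C9 mono-tosylhydrazone of F5 | c1ccccc1COC[C@]12CC=CC(C)(C)[C@]13C[C@@H]([C@@H](C)[C@H]3OCc4ccccc4)C2=NNS(=O)(=O)c5ccc(C)cc5
F7 | step 15 | lower-face C3,C4-epoxide of 23 | CC(=O)OC[C@]12C[C@H]4O[C@H]4C(C)(C)[C@]13C[C@@H]1[C@H]2[C@]1(C)[C@H]3OC(C)=O
F8 | step 15 | C3 upper-face acetate with C4 lower-face alcohol | CC(=O)OC[C@]12C[C@H](OC(C)=O)[C@@H](O)C(C)(C)[C@]13C[C@@H]1[C@H]2[C@]1(C)[C@H]3OC(C)=O
F9 | step 15 | C3-acetoxy C4 ketone | CC(=O)OC[C@]12C[C@H](OC(C)=O)C(=O)C(C)(C)[C@]13C[C@@H]1[C@H]2[C@]1(C)[C@H]3OC(C)=O
A1 | alternative 1 | dienoyl chloride with ring A C1=C6 alkene and C3/C4 acetonide | CC(C)(C)[Si](C)(C)OCC=1C[C@@H]2OC(C)(C)O[C@@H]2C(C)(C)C=1CC/C(C)=C/C(Cl)=O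
A2 | alternative 1 | vinylketene from A1 | CC(C)(C)[Si](C)(C)OCC=1C[C@@H]2OC(C)(C)O[C@@H]2C(C)(C)C=1C/C=C(/C)C=C=O
A3 | alternative 1 | bicyclo[3.1.1]heptenone fused to ring A across C1–C6 | CC(C)(C)[Si](C)(C)OC[C@]12C[C@@H]5OC(C)(C)O[C@@H]5C(C)(C)[C@]13CC=C(C)[C@H]2C3=O
A4 | alternative 2 | cage dialdehyde (C3 and C4 aldehydes) | CC(=O)OC[C@@]1(CC=O)[C@H]2[C@H]3C[C@]1(C(C)(C)C=O)[C@H](OC(C)=O)[C@@]23C
A5 | alternative 2 | ring A hydroxy ketone (C3 ketone, C4 hydroxyl) | CC(=O)OC[C@]12CC(=O)[C@H](O)C(C)(C)[C@]13C[C@@H]1[C@H]2[C@]1(C)[C@H]3OC(C)=O
A6 | alternative 3 | cross-conjugated dienone (C9=C10–C11(=O)–C6=C1) with ring A carbonate | CC(C)(C)[Si](c1ccccc1)(c1ccccc1)OCC=2C[C@@H]3OC(=O)O[C@@H]3C(C)(C)C=2C(=O)/C(C)=C/OCc4ccccc4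
A7 | alternative 3 | phenyl vinyl sulfide | C=CSc1ccccc1
A8 | alternative 3 | C7-phenylthio bicyclo[2.2.1]heptan-7-one fused to ring A | CC(C)(C)[Si](c1ccccc1)(c1ccccc1)OC[C@]12C[C@@H]5OC(=O)O[C@@H]5C(C)(C)[C@]13[C@@H](Sc4ccccc4)C[C@](C)([C@@H]2OCc6ccccc6)C3=O
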